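**Retrosynthetic overview**
1. Feature: with the ring numbered C1 (quaternary oxirane carbon carrying C7H2OBz), C2 (OBz), C3 (OH), C4=C5 and C6 (oxirane CH), the unit C7–C1–C6 lies beside the C4=C5 double bond. Once C7 is a carboxyl carbon and the oxirane is opened to O1/O6, this is a γ,δ-unsaturated acid whose C1–C6 bond is the one a [3,3] shift makes.
2. Endgame, backwards: C3–OH ⇐ silyl ether; oxirane ⇐ trans C1–OH/C6–OMs (inversion at C6); C2 and C7 benzoates ⇐ acetonide diol and C7 carbinol ⇐ acid 16.
3. Key disconnection: cyclohexene acid 16 ⇐ δ-lactone 13 (C7 carbonyl, O-silylated C1, lactone oxygen on C4, E-CH=CH–OPMB as C5=C6) by Ireland–Claisen ring contraction.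
4. Lactone 13 ⇐ alkynyl lactone 10 (E-hydroboration, copper-mediated etherification) ⇐ 3,4-O-isopropylidene-D-galacturonic acid 5 (alkyne homologation of the lactol, lactonisation onto O2) ⇐ benzyl β-D-galactopyranoside 1.
5. Ring order: dioxolane (step 1), pyranose opened (step 4), δ-lactone (step 5), carbocycle (step 8), oxirane (step 15).

Key step: step 8

Remark on configuration: in the numbering above the target is the (1S,2R,3R,6S) isomer; C7 lies on one ring face and the oxirane oxygen, O2 and O3 lie on the other.
Remark on the sugar: the D-galacturonic acid skeleton is entered through commercial benzyl β-D-galactopyranoside and oxidised at C6 in step 2, because the free uronic acid does not give a 3,4-mono-acetonide with a free anomeric position cleanly.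

**Step 1**
Reactants: 1 benzyl β-D-galactopyranoside; 2 2,2-dimethoxypropane
Product: 3 benzyl 3,4-O-isopropylidene-β-D-galactopyranoside
Conditions: Me2C(OMe)2, CSA (cat.), acetone, rt; Et3N; then MeOH/H2O (10:1), 50 °C
Reagents that add atoms: 2,2-dimethoxypropane (compound 2), COC(C)(C)OC
Why: Acid-catalysed transacetalisation places the dioxolane on the only cis-vicinal diol (O3 equatorial, O4 axial), the kinetic 6-O mixed acetal being solvolysed on work-up, and no stereocentre is touched.

**Step 2**
Reactants: 3 benzyl 3,4-O-isopropylidene-β-D-galactopyranoside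
Product: 4 benzyl 3,4-O-isopropylidene-β-D-galactopyranosiduronic acid
Conditions: TEMPO (0.2 equiv), PhI(OAc)2 (2.5 equiv), CH2Cl2/H2O (2:1), rt
Reagents that add atoms: water, O
Why: Oxoammonium-mediated (TEMPO/PhI(OAc)2) oxidation is selective for the primary C6 carbinol over the secondary O2–H and carries it through the aldehyde hydrate to the carboxylic acid.

**Step 3**
Reactants: 4 benzyl 3,4-O-isopropylidene-β-D-galactopyranosiduronic acid
Product: 5 3,4-O-isopropylidene-D-galactopyranuronic acid (free lactol)
Conditions: H2 (1 atm), Pd/C (10 %), EtOH, rt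
Reagents that add atoms: none
Why: Catalytic hydrogenolysis cleaves the benzylic anomeric C–O bond and leaves acetonide and acid intact, so the aldehyde carbon is unmasked as its lactol.

**Step 4**
Reactants: 5 3,4-O-isopropylidene-D-galactopyranuronic acid; 6 dimethyl (1-diazo-2-oxopropyl)phosphonate
Product: 7 6,7-dideoxy-3,4-O-isopropylidene-L-galacto-hept-6-ynonic acid
Conditions: 6 (1.5 equiv), K2CO3 (3.5 equiv), MeOH, 0 °C → rt; aqueous work-up at pH 3
Reagents that add atoms: dimethyl (1-diazo-2-oxopropyl)phosphonate (compound 6), COP(=O)(OC)C(=[N+]=[N-])C(C)=O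
Why: Seyferth–Gilbert homologation in the Ohira–Bestmann version: the diazomethylphosphonate anion released by methanolysis intercepts the open-chain aldehyde in equilibrium with the lactol and, after loss of dimethyl phosphate and N2 and a 1,2-hydrogen shift, leaves the terminal alkyne, with the adjacent carbinol centre expected to survive the mild carbonate base and carboxylate and hydroxyls as spectators in methanol.

**Step 5**
Reactants: 7 6,7-dideoxy-3,4-O-isopropylidene-L-galacto-hept-6-ynonic acid; 8 chlorotriethylsilane
Product: 10 6,7-dideoxy-3,4-O-isopropylidene-2-O-triethylsilyl-L-galacto-hept-6-ynono-1,5-lactone, via hydroxy lactone 9 (not isolated)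
Conditions: EDC·HCl (1.3 equiv), DMAP (0.1 equiv), CH2Cl2 (0.01 M), 0 °C → rt; then imidazole, Et3SiCl, 0 °C
Reagents that add atoms: chlorotriethylsilane (compound 8), CC[Si](Cl)(CC)CC
Why: Carbodiimide (Steglich-type) lactonisation can close only onto the δ-hydroxyl (the former O2 of the sugar, 6-exo-trig) because the α-hydroxyl cannot reach the activated carboxyl, and the remaining α-hydroxyl is then silylated, all four stereocentres being carried over.

**Step 6**
Reactants: 10 alkynyl δ-lactone
Product: 11 E-alkenyl pinacol boronate δ-lactone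
Conditions: pinacolborane (1.5 equiv), Cp2Zr(H)Cl (10 mol %), Et3N (10 mol %), CH2Cl2, 40 °C
Reagents that add atoms: pinacolborane, [H]B1OC(C)(C)C(C)(C)O1
Why: Zirconocene-hydride-catalysed hydroboration of a terminal alkyne is a syn, anti-Markovnikov addition, so only the E-alkenyl boronate can form, and pinacolborane leaves lactone, silyl ether and acetal alone.

**Step 7**
Reactants: 11 E-alkenyl pinacol boronate δ-lactone; 12 4-methoxybenzyl alcohol
Product: 13 E-2-(4-methoxybenzyloxy)vinyl δ-lactone (Claisen precursor)
Conditions: 12 (10 equiv), Cu(OAc)2 (2 equiv), Et3N (4 equiv), 4 Å MS, CH2Cl2, rt, air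
Reagents that add atoms: 4-methoxybenzyl alcohol (compound 12), COc1ccc(CO)cc1
Why: Chan–Lam-type oxidative C–O coupling of an alkenyl boronate with an alcohol (transmetalation to divalent copper, then C–O reductive elimination from trivalent copper) retains alkene geometry, so the E-boronate should give the E-enol ether under amine-buffered room-temperature conditions that the lactone tolerates.

**Step 8**
Reactants: 13 E-2-(4-methoxybenzyloxy)vinyl δ-lactone
Product: 16 1-triethylsilyloxy-6-(4-methoxybenzyloxy)-2,3-isopropylidenedioxycyclohex-4-ene-1-carboxylic acid, via silyl ketene acetal 14 (not isolated), via trimethylsilyl ester 15 (not isolated)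
Conditions: Me3SiCl/Et3N (premixed, 6 equiv), THF, −78 °C; LiN(SiMe3)2 (1.5 equiv) added slowly, −78 °C, 1 h, then rt; toluene, 80 °C; pH 5 aqueous buffer/THF, rt
Reagents that add atoms: chlorotrimethylsilane, C[Si](C)(C)Cl (its silyl group is carried by 14 and 15 only)
Why: Deprotonation at C1 with Me3SiCl already in the flask traps the lactone enolate as the cyclic silyl ketene acetal 14 before the C2 acetonide oxygen can be expelled, and on warming 14 undergoes a concerted suprafacial [3,3] sigmatropic shift across C1=C7–O–C4–C5=C6 that makes C1–C6, breaks O–C4 and leaves the C4=C5 double bond and silyl ester 15, which the buffer hydrolyses to 16. The closest known reactions are the Ireland–Claisen ring contraction of alkenyl lactones, the dioxanone-to-dihydropyran Claisen rearrangement and ester-enolate Claisen shifts onto glycal enol ethers. The carbocycle C1–C2–C3–C4–C5–C6 closes in a 6-endo sense at the distal enol-ether carbon, and because the ketene acetal is endocyclic and C1 and C4 stay linked through C2–C3, the six-atom array must be a boat (bicyclo[2.2.2]octene-like). C1 is set by the C4 configuration: the alkenyl arm is cis to the acetonide oxygens and can reach only the C1 face on its own side, which puts C7 anti to O2 and O3. C6 is set by the E geometry of the enol ether, which in the boat turns the 4-methoxybenzyloxy group away from the C2–C3 bridge and so places O6 cis to C7 and trans to O1. The step needs silylation to outrun β-elimination, which the internal quench at −78 °C secures, and a single enol-ether geometry, which steps 6 and 7 secure, while the donor oxygen at C6 and the silyloxy group at C7 both accelerate the shift.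

**Step 9**
Reactants: 16 cyclohexene carboxylic acid
Product: 17 1-(hydroxymethyl)-1-triethylsilyloxy-6-(4-methoxybenzyloxy)-2,3-isopropylidenedioxycyclohex-4-ene
Conditions: LiAlH4 (3 equiv), THF, 0 °C → rt; Fieser work-up at 0 °C
Reagents that add atoms: none
Why: Hydride reduction takes the hindered carboxylic acid to the primary carbinol without touching ethers, acetal or the ring alkene, and the cold quench of the aluminium alkoxide guards against 1,4-silyl migration from O1 to O7.

**Step 10**
Reactants: 17 C7 carbinol; 18 benzoyl chloride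
Product: 19 C7 benzoate of 17
Conditions: BzCl (1.3 equiv), pyridine, DMAP (cat.), CH2Cl2, 0 °C → rt
Reagents that add atoms: benzoyl chloride (compound 18), O=C(Cl)c1ccccc1
Why: Nucleophile-catalysed acylation of the only free hydroxyl installs the C7 benzoate.

**Step 11**
Reactants: 19 C7 benzoate
Product: 20 [1,2,3-trihydroxy-6-(4-methoxybenzyloxy)cyclohex-4-en-1-yl]methyl benzoate
Conditions: AcOH/H2O/THF (3:1:1), 55 °C
Reagents that add atoms: none
Why: Acid-catalysed hydrolysis removes the dioxolane and the triethylsilyl ether in one operation by acetal C–O and Si–O cleavage, so every ring C–O bond keeps its configuration, while benzoate and PMB ether withstand dilute acetic acid.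

**Step 12**
Reactants: 20 triol
Product: 21 3-O-tert-butyldimethylsilyl ether of 20
Conditions: t-BuMe2SiCl (1.1 equiv), imidazole, DMF, −20 °C → 0 °C
Reagents that add atoms: tert-butyldimethylsilyl chloride, CC(C)(C)[Si](C)(C)Cl
Why: Kinetic silylation should favour the allylic O3–H, flanked by an sp2 carbon, over O2–H, which is neopentyl-like beside the fully substituted C1, and it leaves the tertiary O1–H untouched.

**Step 13**
Reactants: 21 3-O-silyl diol; 18 benzoyl chloride
Product: 22 2-O-benzoyl-3-O-tert-butyldimethylsilyl derivative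
Conditions: BzCl (2 equiv), DMAP (0.3 equiv), pyridine, rt → 40 °C
Reagents that add atoms: benzoyl chloride (compound 18), O=C(Cl)c1ccccc1
Why: DMAP-catalysed acylation esterifies the remaining secondary hydroxyl at C2, the tertiary O1–H being too hindered to compete.

**Step 14**
Reactants: 22 dibenzoate PMB ether
Product: 23 trans-1,6-diol
Conditions: DDQ (1.3 equiv), CH2Cl2/pH 7 phosphate buffer (10:1), 0 °C
Reagents that add atoms: none
Why: Oxidative cleavage of the PMB ether (hydride abstraction, hydrolysis of the oxocarbenium ion) frees the C6 hydroxyl with retention, the aqueous buffer preventing acetal formation with O1–H and loss of the silyl ether.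

**Step 15**
Reactants: 23 trans-1,6-diol
Product: 25 target 3-O-tert-butyldimethylsilyl ether, via allylic mesylate 24 (not isolated)
Conditions: Ms2O (1.3 equiv), Et3N, CH2Cl2, −20 °C; then DBU (2 equiv), 0 °C → rt
Reagents that add atoms: methanesulfonic anhydride, CS(=O)(=O)OS(C)(=O)=O (its sulfonyl group is carried by 24 only)
Why: Sulfonylation of the secondary C6–OH (the tertiary O1–H is inert) followed by intramolecular Williamson-type SN2 displacement by the O1 alkoxide from the opposite face (trans-diaxial in the half-chair) closes the oxirane with inversion at C6 and retention at C1, which puts the epoxide oxygen cis to O2 and O3 and anti to C7, and the chloride-free anhydride avoids allylic substitution.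

**Step 16**
Reactants: 25 target 3-O-tert-butyldimethylsilyl ether
Product: 26 target, (1S,2R,3R,6S)-2-benzoyloxy-1-(benzoyloxymethyl)-1,6-epoxycyclohex-4-en-3-ol
Conditions: HF·pyridine, pyridine, THF, 0 °C → rt
Reagents that add atoms: none
Why: Pyridine-buffered fluoride desilylation frees O3–H without the basic conditions that would move the C2 benzoate to O3 and without opening the vinyl oxirane.

**Compound list**
1 | benzyl β-D-galactopyranoside | OC[C@H]1O[C@@H](OCc2ccccc2)[C@H](O)[C@@H](O)[C@H]1O | starting material
2 | 2,2-dimethoxypropane | COC(C)(C)OC | starting material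
3 | benzyl 3,4-O-isopropylidene-β-D-galactopyranoside | OC[C@H]1O[C@@H](OCc2ccccc2)[C@H](O)[C@H]3OC(C)(C)O[C@@H]13 | intermediate
4 | benzyl 3,4-O-isopropylidene-β-D-galactopyranosiduronic acid | OC(=O)[C@H]1O[C@@H](OCc2ccccc2)[C@H](O)[C@H]3OC(C)(C)O[C@@H]13 | intermediate
5 | 3,4-O-isopropylidene-D-galactopyranuronic acid, free lactol, both anomers | OC(=O)[C@H]1OC(O)[C@H](O)[C@H]3OC(C)(C)O[C@@H]13 | intermediate
6 | dimethyl (1-diazo-2-oxopropyl)phosphonate | COP(=O)(OC)C(=[N+]=[N-])C(C)=O | starting material
7 | 6,7-dideoxy-3,4-O-isopropylidene-L-galacto-hept-6-ynonic acid (its C2–C5 are C5–C2 of D-galacturonic acid) | C#C[C@H](O)[C@H]1OC(C)(C)O[C@H]1[C@H](O)C(=O)O | intermediate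
8 | chlorotriethylsilane | CC[Si](Cl)(CC)CC | starting material
9 | 6,7-dideoxy-3,4-O-isopropylidene-L-galacto-hept-6-ynono-1,5-lactone (formed in the flask) | O=C1O[C@@H](C#C)[C@H]2OC(C)(C)O[C@H]2[C@@H]1O | intermediate
10 | 6,7-dideoxy-3,4-O-isopropylidene-2-O-triethylsilyl-L-galacto-hept-6-ynono-1,5-lactone | O=C1O[C@@H](C#C)[C@H]2OC(C)(C)O[C@H]2[C@@H]1O[Si](CC)(CC)CC | intermediate
11 | the same lactone carrying an E-2-(pinacolatoboryl)vinyl group on the lactone carbinol carbon | O=C1O[C@@H](/C=C/B3OC(C)(C)C(C)(C)O3)[C@H]2OC(C)(C)O[C@H]2[C@@H]1O[Si](CC)(CC)CC | intermediate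
12 | 4-methoxybenzyl alcohol | COc1ccc(CO)cc1 | starting material
13 | δ-lactone with C7 carbonyl, C1–OSiEt3, C2/C3 acetonide, lactone oxygen on C4 and E-CH=CH–OPMB (C5=C6) on C4, the vinyl group cis to the acetonide oxygens | O=C1O[C@@H](/C=C/OCc3ccc(OC)cc3)[C@H]2OC(C)(C)O[C@H]2[C@@H]1O[Si](CC)(CC)CC | intermediate
14 | cyclic trimethylsilyl ketene acetal of 13 (C1=C7, formed in the flask) | C[Si](C)(C)OC1=C(O[Si](CC)(CC)CC)[C@@H]2OC(C)(C)O[C@@H]2[C@H](/C=C/OCc3ccc(OC)cc3)O1 | intermediate
15 | trimethylsilyl ester of 16 (formed in the flask) | C[Si](C)(C)OC(=O)[C@]1(O[Si](CC)(CC)CC)[C@H](OCc2ccc(OC)cc2)C=C[C@H]3OC(C)(C)O[C@H]31 | intermediate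
16 | 1-triethylsilyloxy-6-(4-methoxybenzyloxy)-2,3-isopropylidenedioxycyclohex-4-ene-1-carboxylic acid; CO2H anti to O1, O2 and O3, O6 cis to CO2H | OC(=O)[C@]1(O[Si](CC)(CC)CC)[C@H](OCc2ccc(OC)cc2)C=C[C@H]3OC(C)(C)O[C@H]31 | intermediate
17 | the C7 carbinol from 16 (CO2H replaced by CH2OH) | OC[C@]1(O[Si](CC)(CC)CC)[C@H](OCc2ccc(OC)cc2)C=C[C@H]3OC(C)(C)O[C@H]31 | intermediate
18 | benzoyl chloride | O=C(Cl)c1ccccc1 | starting material
19 | C7 benzoate of 17 | O=C(OC[C@]1(O[Si](CC)(CC)CC)[C@H](OCc2ccc(OC)cc2)C=C[C@H]3OC(C)(C)O[C@H]31)c1ccccc1 | intermediate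
20 | [1,2,3-trihydroxy-6-(4-methoxybenzyloxy)cyclohex-4-en-1-yl]methyl benzoate; O1, O2, O3 on one face, C7 and O6 on the other | O=C(OC[C@]1(O)[C@H](OCc2ccc(OC)cc2)C=C[C@@H](O)[C@H]1O)c1ccccc1 | intermediate
21 | 3-O-tert-butyldimethylsilyl ether of 20 | O=C(OC[C@]1(O)[C@H](OCc2ccc(OC)cc2)C=C[C@@H](O[Si](C)(C)C(C)(C)C)[C@H]1O)c1ccccc1 | intermediate
22 | 2-O-benzoate of 21 | O=C(OC[C@]1(O)[C@H](OCc2ccc(OC)cc2)C=C[C@@H](O[Si](C)(C)C(C)(C)C)[C@H]1OC(=O)c1ccccc1)c1ccccc1 | intermediate
23 | trans-1,6-diol from 22 (C6–OH free) | O=C(OC[C@]1(O)[C@H](O)C=C[C@@H](O[Si](C)(C)C(C)(C)C)[C@H]1OC(=O)c1ccccc1)c1ccccc1 | intermediate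
24 | 6-O-methanesulfonate of 23 (formed in the flask) | O=C(OC[C@]1(O)[C@H](OS(C)(=O)=O)C=C[C@@H](O[Si](C)(C)C(C)(C)C)[C@H]1OC(=O)c1ccccc1)c1ccccc1 | intermediate
25 | 3-O-tert-butyldimethylsilyl ether of the target | O=C(OC[C@]12O[C@H]1C=C[C@@H](O[Si](C)(C)C(C)(C)C)[C@H]2OC(=O)c1ccccc1)c1ccccc1 | intermediate
26 | (1S,2R,3R,6S)-2-benzoyloxy-1-(benzoyloxymethyl)-1,6-epoxycyclohex-4-en-3-ol (working numbering) | O=C(OC[C@]12O[C@H]1C=C[C@@H](O)[C@H]2OC(=O)c1ccccc1)c1ccccc1 | target

Total step count: 16. Longest linear sequence: 16 steps (1 → 26).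

**Steps most likely to fail**

Step 8. The lactone enolate may expel the C2 acetonide oxygen before it is silylated, or the ketene acetal may ionise at the allylic C4–O bond on heating instead of shifting in concert. The fallback sets out from 13 and makes the ketene acetal without any metal enolate, as an isolable species. Treatment with t-BuMe2SiOTf/Et3N in CH2Cl2 at 0 °C (carbonyl O-silylation, then deprotonation by the amine) should give the tert-butyldimethylsilyl ketene acetal F1. This is freed of ammonium salts and heated in toluene to the tert-butyldimethylsilyl ester F2, which K2CO3 in aqueous methanol cleaves to acid 16, where the route is rejoined.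

Step 7. Transmetalation of the hindered alkenyl boronate may be slow enough for protodeboronation to take over, or the excess alcohol may open the lactone. The fallback sets out from lactol 5 and by-passes steps 4 to 7. Wittig olefination with the ylide from (4-methoxybenzyloxymethyl)triphenylphosphonium chloride F3 (made from PPh3 and 4-methoxybenzyl chloromethyl ether) and KN(SiMe3)2 in THF, used in excess, gives the E-enol ether dihydroxy acid F4 together with its geometric isomer. EDC lactonisation gives the hydroxy lactone F5, from which the unwanted isomer is removed by chromatography, and Et3SiCl/imidazole then gives 13, where the route is rejoined.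

Step 12. Discrimination between O3–H and O2–H may be poor, since the equatorial O2–H can compete despite its crowded surroundings, or the silyl group may wander between the cis oxygens. The fallback sets out from triol 20 and reverses the order of events. Bu2SnO in methanol at reflux, then evaporation, gives the dibutylstannylene acetal F6 (drawn across O2/O3, not isolated). BzCl in toluene at rt is expected to deliver the acyl group to the equatorial oxygen of the cis-diol, O2, in the half-chair that keeps C7H2OBz equatorial, giving the 2-O-benzoate F7. t-BuMe2SiCl/imidazole then silylates the one unhindered secondary hydroxyl left (O3) and the route is rejoined at 22.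

**Further compounds**
F1 | step 8 | tert-butyldimethylsilyl ketene acetal of lactone 13 | CC(C)(C)[Si](C)(C)OC1=C(O[Si](CC)(CC)CC)[C@@H]2OC(C)(C)O[C@@H]2[C@H](/C=C/OCc3ccc(OC)cc3)O1
F2 | step 8 | tert-butyldimethylsilyl ester of acid 16 | CC(C)(C)[Si](C)(C)OC(=O)[C@]1(O[Si](CC)(CC)CC)[C@H](OCc2ccc(OC)cc2)C=C[C@H]3OC(C)(C)O[C@H]31
F3 | step 7 | (4-methoxybenzyloxymethyl)triphenylphosphonium chloride | COc1ccc(COC[P+](c2ccccc2)(c2ccccc2)c2ccccc2)cc1.[Cl-]
F4 | step 7 | E-enol ether dihydroxy acid (7 with E-CH=CH–OPMB in place of the alkyne) | COc1ccc(CO/C=C/[C@H](O)[C@H]2OC(C)(C)O[C@H]2[C@H](O)C(=O)O)cc1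
F5 | step 7 | hydroxy lactone (13 without the triethylsilyl group) | O=C1O[C@@H](/C=C/OCc3ccc(OC)cc3)[C@H]2OC(C)(C)O[C@H]2[C@@H]1O
F6 | step 12 | 2,3-O-dibutylstannylene acetal of triol 20 | O=C(OC[C@]1(O)[C@H](OCc2ccc(OC)cc2)C=C[C@H]3O[Sn](CCCC)(CCCC)O[C@@H]13)c1ccccc1
F7 | step 12 | 2-O-benzoate of triol 20 (O1–H and O3–H free) | O=C(OC[C@]1(O)[C@H](OCc2ccc(OC)cc2)C=C[C@@H](O)[C@H]1OC(=O)c1ccccc1)c1ccccc1
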